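**Strategy.** The plan cuts ring A at C4–C5 and places the lactone carbon C19 between them. Ring A is therefore first made as the seven-membered ring C3–C4–C19–C5–C10–C1–C2, bridged by the future lactone oxygen (C3–O–C10), through an intramolecular (4+3) cycloaddition of a bromo-oxyallyl cation with a furan that also closes ring B. The key step contracts it: in the precursor, a C19 carbinol with bromine and the C18 methyl on C4, the alkoxide drives a 1,2-shift of C5 from C19 to C4, expelling bromide, making C19 the exocyclic carbonyl and fixing the C4 quaternary centre. It exploits the C4(C18)(C19)–C5 array and the C10 oxygen of ring A. Bridge opening, lactonisation, dihydroxylation and ring D closure follow.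

Key step: step 12

Remark: gibberellane numbering (C1–C19) is used for all intermediates; α is the face of the lactone oxygen, β the face of H5 and H9.
Remark: step 7 is not expected to control C6; compounds 11–16 are C6 epimer mixtures, drawn with the configuration that the base treatment in step 12 makes uniform.
Remark: 3 is epimeric at its enolisable carbon, and the C4 configuration of 13 and the carbinol configuration of 16 are inconsequential; the epimer expected to predominate is drawn.

Step 1
Reactants: 1 (E)-3-(furan-2-yl)prop-2-enal; 2 methyl 4-methoxy-3-oxobutanoate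
Product: 4 methyl trans-2-(furan-2-yl)-5-methoxy-6-oxocyclohex-4-ene-1-carboxylate (furyl carbon C9 R), via Michael adduct 3 (not isolated)
Conditions: (S)-α,α-diphenylprolinol trimethylsilyl ether (10 mol %), PhCO2H (10 mol %), toluene, rt; then TsOH·H2O (20 mol %), 80 °C
Reagents that add atoms: none
Why: Iminium-activated Michael addition of the β-keto ester to the enal (Si-face attack under the (S)-catalyst should set C9 as R), then acid-mediated aldol condensation of the methoxymethyl ketone onto the aldehyde (organocatalytic Michael/aldol annulation), should give a 2-methoxy enone that already carries the C13 oxygen.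

Step 2
Reactants: 4 β-keto ester
Product: 5 methyl 2-(furan-2-yl)-5-methoxy-1-(2-methoxy-2-oxoethyl)-6-oxocyclohex-4-ene-1-carboxylate
Conditions: K2CO3, acetone, rt
Reagents that add atoms: methyl bromoacetate COC(=O)CBr
Why: C-alkylation of the β-keto ester anion (enolate alkylation) should be regiospecific at C8 and needs no strong base; the C8 configuration formed here is transient.

Step 3
Reactants: 5 quaternary β-keto ester
Product: 6 methyl 2-[trans-6-(furan-2-yl)-3-methoxy-2-oxocyclohex-3-en-1-yl]acetate
Conditions: LiCl, H2O, DMSO, 140 °C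
Reagents that add atoms: none
Why: Krapcho dealkoxycarbonylation should remove only the activated β-keto ester carboxylate, and the enolisable C8 should settle trans to the furyl group.

Step 4
Reactants: 6 keto ester
Product: 7 methyl 2-[6-(furan-2-yl)-3-methoxy-2-oxo-1-(3-triisopropylsilylprop-2-yn-1-yl)cyclohex-3-en-1-yl]acetate (acetate arm cis, propargyl arm trans to furyl)
Conditions: LiN(i-Pr)2 (1.05 equiv), THF, −78 °C; then the bromide, DMPU, −78 → −30 °C
Reagents that add atoms: 3-bromo-1-(triisopropylsilyl)prop-1-yne CC(C)[Si](C(C)C)(C(C)C)C#CCBr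
Why: Kinetic α′-deprotonation of the enone (the ketone C–H is the most acidic) and alkylation anti to the C9 furyl group should create quaternary C8 with C15 trans and the C6 arm cis to the furan, as ring B will require.

Step 5
Reactants: 7 enone
Product: 8 tosylhydrazone of 7
Conditions: TsNHNH2, AcOH (cat.), EtOH, 60 °C
Reagents that add atoms: 4-methylbenzenesulfonohydrazide Cc1ccc(cc1)S(=O)(=O)NN
Why: Condensation at the only ketone (hydrazone formation) prepares the reductive removal of the C14 oxygen.

Step 6
Reactants: 8 tosylhydrazone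
Product: 10 methyl 2-[8-(furan-2-yl)-7-(3-triisopropylsilylprop-2-yn-1-yl)-1,4-dioxaspiro[4.5]decan-7-yl]acetate, via enol ether 9 (not isolated)
Conditions: catecholborane, CHCl3, 0 °C; NaOAc·3H2O, 60 °C; then HOCH2CH2OH, PPTS, CH2Cl2, rt
Reagents that add atoms: ethane-1,2-diol OCCO
Why: Hydride reduction of the unsaturated tosylhydrazone, sulfinate loss and retro-ene shift of the allylic diazene (alkene-walk reduction) should leave C14 as CH and C13 as a methyl enol ether, which acid-catalysed exchange with the diol turns into the dioxolane (net 1,2-carbonyl transposition).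

Step 7
Reactants: 10 ketal ester
Product: 11 methyl 2-[8-(furan-2-yl)-7-(3-triisopropylsilylprop-2-yn-1-yl)-1,4-dioxaspiro[4.5]decan-7-yl]-4-[methoxy(methyl)amino]-4-oxobutanoate
Conditions: LiN(i-Pr)2, THF, −78 °C; then the bromoamide, −78 → −40 °C
Reagents that add atoms: 2-bromo-N-methoxy-N-methylacetamide CON(C)C(=O)CBr
Why: The ester enolate (the only acidic C–H left) should be alkylated by the α-bromo amide (enolate alkylation), joining C5 to C6.

Step 8
Reactants: 11 Weinreb amide
Product: 12 methyl 5,5-dibromo-2-[8-(furan-2-yl)-7-(3-triisopropylsilylprop-2-yn-1-yl)-1,4-dioxaspiro[4.5]decan-7-yl]-4-oxohexanoate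
Conditions: CH3CHBr2, LiN(i-Pr)2, THF, −100 °C; then 11, −100 → −78 °C; AcOH
Reagents that add atoms: 1,1-dibromoethane CC(Br)Br
Why: 1,1-Dibromoethyllithium should add once to the Weinreb amide (chelated tetrahedral intermediate, hindered methyl ester untouched) to give the α,α-dibromo ketone that holds C19, C4 and C18.

Step 9
Reactants: 12 dibromo ketone
Product: 13 (4+3) cycloadduct (oxygen-bridged seven-membered bromoketone trans-fused to ring B; Br anti to the bridge)
Conditions: Et3N, CF3CH2OH, 0 °C → rt
Reagents that add atoms: none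
Why: Enolisation at C5 and loss of bromide from C4 should give a bromo-oxyallyl cation that adds across the furan 2,5-positions ((4+3) cycloaddition, ring B closed as a five-membered ring by the tether C9–C8–C6); the short tether fits only the extended arrangement, which gives the trans C5–C10 fusion (H5 β, C6 syn to the bridge), and the furan should turn its oxygen, not its C3–H, toward the C11 methylene, which sets the C10 oxygen α relative to C9.

Step 10
Reactants: 13 cycloadduct
Product: 15 bromoketone with Br syn to the oxygen bridge (α) and C18 methyl β, via silyl enol ether 14 (not isolated)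
Conditions: Zn, Me3SiCl, TMEDA, Et2O, 0 °C → rt; filter; then NBS, THF, −78 °C
Reagents that add atoms: N-bromosuccinimide O=C1CCC(=O)N1Br; chlorotrimethylsilane C[Si](C)(C)Cl (its atoms stay only in 14)
Why: Reductive silylation should give the regiodefined C19–C4 enol ether whatever the C4 configuration of 13, and bromination from the exposed face of the oxygen bridge (exo attack on an oxabicyclic enol ether) should place bromine on C4 syn to the bridge, as the shift requires.

Step 11
Reactants: 15 bromoketone
Product: 16 bromohydrin (C19 carbinol)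
Conditions: NaBH4, MeOH/THF, −20 → 0 °C
Reagents that add atoms: none
Why: Hydride reduction of the C19 ketone removes the carbonyl without enolising C5, so the later base treatment cannot enter a cyclopropanone (Favorskii) pathway.

Step 12
Reactants: 16 bromohydrin
Product: 17 ring-contracted aldehyde (7-oxabicyclo[2.2.1]hept-2-ene ring A; C4 bears CHO α and CH3 β; 6β-CO2Me)
Conditions: KH, THF, 0 °C → rt; then NaOMe, MeOH, 50 °C
Reagents that add atoms: none
Why: Deprotonation gives the C19 alkoxide, whose electron push drives the 1,2-shift of the C19–C5 bond to C4 with backside displacement of bromide, so that C19 becomes the formyl group and the seven-membered carbocycle C3–C4–C19–C5–C10–C1–C2 contracts to ring A (C3–C4–C5–C10–C1–C2). The closest known reaction type is the quasi-Favorskii (semipinacol) rearrangement of α-halo carbinols and ketones obtained from (4+3) cycloadducts. Ring A is closed by this suprafacial 1,2-alkyl shift, a ring contraction in which C5 bridges C19 and C4 (3-exo-tet-like displacement at C4), not by a new cyclisation. C4 is the new stereocentre: inversion at C4, fixed by the bromine placed syn to the oxygen bridge in step 10, leaves C19 syn to the bridge (α) and C18 β, while C5 migrates with retention. The step needs migration of C5 rather than epoxide closure, hydride shift or loss of HBr; the trans fusion to ring B holds the bridged ring in the boat form in which only the C19–C5 bond is antiperiplanar to C4–Br, while O and H on C19 are gauche to it. The following methoxide treatment should equilibrate the C6 ester to the less hindered β position (trans to C4), the aldehyde being non-enolisable.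

Step 13
Reactants: 17 aldehyde ester
Product: 18 triol (10α-OH, 19-OH, 7-OH; 2,3-alkene)
Conditions: i-Bu2AlH (excess, slow addition), Ni(cod)2 (10 mol %), Ph2P(CH2)4PPh2 (20 mol %), toluene, 0 → 60 °C; aqueous potassium sodium tartrate
Reagents that add atoms: none
Why: i-Bu2AlH should reduce aldehyde and ester, and nickel-catalysed hydroalumination of the strained alkene (aluminium on the less hindered C2, hydrogen on C1) followed by β-alkoxide elimination should cleave C3–O, leaving the tertiary C10 alkoxide and the 2,3-alkene (reductive ring opening of an oxabicyclic alkene).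

Step 14
Reactants: 18 triol
Product: 19 7-O-tert-butyldimethylsilyl ether of 18
Conditions: t-BuMe2SiCl (1.05 equiv), imidazole, CH2Cl2, −20 °C
Reagents that add atoms: tert-butylchlorodimethylsilane CC(C)(C)[Si](C)(C)Cl
Why: Silylation should select the less hindered primary C7 hydroxyl (the C19 hydroxyl is neopentyl, the C10 hydroxyl tertiary), so that C19 cannot later form a lactol with C7.

Step 15
Reactants: 19 silyl ether diol
Product: 20 19,10-lactone
Conditions: TEMPO (20 mol %), PhI(OAc)2, CH2Cl2, rt
Reagents that add atoms: none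
Why: Oxoammonium oxidation of the C19 alcohol, lactol formation with the cis-1,3-diaxial C10 hydroxyl and further oxidation (oxidative lactonisation of a 1,4-diol) should close the γ-lactone.

Step 16
Reactants: 20 lactone
Product: 21 7-alcohol with terminal alkyne
Conditions: Bu4NF, AcOH, THF, rt
Reagents that add atoms: none
Why: Fluoride should cleave both the silyl ether and the alkynyl–silicon bond (desilylation) under buffered conditions that spare the lactone.

Step 17
Reactants: 21 alcohol
Product: 23 13-keto 7-carboxylic acid, via ketal acid 22 (not isolated)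
Conditions: CrO3, H2SO4, H2O, acetone, 0 °C; then 1 M HCl, THF, rt
Reagents that add atoms: water O
Why: Jones oxidation should take the primary alcohol to the acid, and aqueous acid then hydrolyses the dioxolane to the C13 ketone.

Step 18
Reactants: 23 keto acid
Product: 24 2β,3β-diol
Conditions: OsO4 (5 mol %), N-methylmorpholine N-oxide, acetone/H2O, rt
Reagents that add atoms: osmium tetroxide O=[Os](=O)(=O)=O (catalytic oxygen carrier); N-methylmorpholine N-oxide C[N+]1([O-])CCOCC1; water O
Why: Upjohn syn-dihydroxylation of the only alkene should occur on the β face, anti to the lactone bridge that spans C4 and C10 on the α face, and the alkyne reacts much more slowly.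

Step 19
Reactants: 24 diol keto acid
Product: 25 the target gibberellin (2β,3β,10,13-tetrahydroxy-20-norgibberell-16-ene-7,19-dioic acid 19,10-lactone)
Conditions: SmI2 (excess), HMPA, t-BuOH, THF, −20 °C → rt
Reagents that add atoms: none
Why: The ketyl radical of the C13 ketone should add 5-exo-dig to the alkyne (ketyl–alkyne reductive cyclisation), closing ring D with the tertiary 13-hydroxyl and the 16-methylene; the bridged geometry allows only one C13 configuration.

**Compound list**

1 | (E)-3-(furan-2-yl)prop-2-enal | O=C/C=C/c1ccco1 | starting material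
2 | methyl 4-methoxy-3-oxobutanoate | COCC(=O)CC(=O)OC | starting material
3 | methyl (3R)-3-(furan-2-yl)-2-(methoxyacetyl)-5-oxopentanoate (epimers at C2) | COCC(=O)C(C(=O)OC)[C@@H](CC=O)c1ccco1 | intermediate
4 | methyl trans-2-(furan-2-yl)-5-methoxy-6-oxocyclohex-4-ene-1-carboxylate (C9 R) | COC(=O)[C@@H]1C(=O)C(OC)=CC[C@H]1c1ccco1 | intermediate
5 | methyl 2-(furan-2-yl)-5-methoxy-1-(2-methoxy-2-oxoethyl)-6-oxocyclohex-4-ene-1-carboxylate (acetate arm trans to furyl) | COC(=O)C[C@]1(C(=O)OC)C(=O)C(OC)=CC[C@H]1c1ccco1 | intermediate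
6 | methyl 2-[trans-6-(furan-2-yl)-3-methoxy-2-oxocyclohex-3-en-1-yl]acetate | COC(=O)C[C@@H]1C(=O)C(OC)=CC[C@H]1c1ccco1 | intermediate
7 | methyl 2-[6-(furan-2-yl)-3-methoxy-2-oxo-1-(3-triisopropylsilylprop-2-yn-1-yl)cyclohex-3-en-1-yl]acetate (acetate arm cis, propargyl arm trans to furyl) | CC(C)[Si](C(C)C)(C(C)C)C#CC[C@]1(CC(=O)OC)C(=O)C(OC)=CC[C@H]1c1ccco1 | intermediate
8 | 4-methylbenzenesulfonylhydrazone of 7 (NHTs anti to C8) | CC(C)[Si](C(C)C)(C(C)C)C#CC[C@]1(CC(=O)OC)/C(=N/NS(=O)(=O)c2ccc(C)cc2)C(OC)=CC[C@H]1c1ccco1 | intermediate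
9 | methyl 2-[6-(furan-2-yl)-3-methoxy-1-(3-triisopropylsilylprop-2-yn-1-yl)cyclohex-2-en-1-yl]acetate (C13 methyl enol ether) | CC(C)[Si](C(C)C)(C(C)C)C#CC[C@]1(CC(=O)OC)C=C(OC)CC[C@H]1c1ccco1 | intermediate
10 | methyl 2-[8-(furan-2-yl)-7-(3-triisopropylsilylprop-2-yn-1-yl)-1,4-dioxaspiro[4.5]decan-7-yl]acetate (acetate arm cis to furyl) | CC(C)[Si](C(C)C)(C(C)C)C#CC[C@]1(CC(=O)OC)CC2(OCCO2)CC[C@H]1c1ccco1 | intermediate
11 | methyl 2-[ring as in 10]-4-[methoxy(methyl)amino]-4-oxobutanoate | CC(C)[Si](C(C)C)(C(C)C)C#CC[C@]1([C@H](CC(=O)N(C)OC)C(=O)OC)CC2(OCCO2)CC[C@H]1c1ccco1 | intermediate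
12 | methyl 5,5-dibromo-4-oxo-2-[ring as in 10]hexanoate | CC(C)[Si](C(C)C)(C(C)C)C#CC[C@]1([C@H](CC(=O)C(C)(Br)Br)C(=O)OC)CC2(OCCO2)CC[C@H]1c1ccco1 | intermediate
13 | cycloadduct: 8-oxabicyclo[3.2.1]oct-6-en-3-one (C3–O–C10 bridge α, C1=C2, C19 ketone, C4 with CH3 α and Br β) trans-fused at C5–C10 to ring B (6β-CO2Me), ring B cis-fused to ring C (C13 dioxolane), C8 β-CH2C≡CSi(i-Pr)3 | CC(C)[Si](C(C)C)(C(C)C)C#CC[C@]23CC4(OCCO4)CC[C@H]2[C@@]15C=C[C@@H](O1)[C@](C)(Br)C(=O)[C@H]5[C@@H]3C(=O)OC | intermediate
14 | trimethylsilyl enol ether C19(OSiMe3)=C4(CH3) of 13 | CC(C)[Si](C(C)C)(C(C)C)C#CC[C@]23CC4(OCCO4)CC[C@H]2[C@@]15C=C[C@@H](O1)C(C)=C(O[Si](C)(C)C)[C@H]5[C@@H]3C(=O)OC | intermediate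
15 | C4 epimer of 13: Br α (syn to the oxygen bridge), CH3 β | CC(C)[Si](C(C)C)(C(C)C)C#CC[C@]23CC4(OCCO4)CC[C@H]2[C@@]15C=C[C@@H](O1)[C@@](C)(Br)C(=O)[C@H]5[C@@H]3C(=O)OC | intermediate
16 | C19 alcohol of 15 (OH α) | CC(C)[Si](C(C)C)(C(C)C)C#CC[C@]23CC4(OCCO4)CC[C@H]2[C@@]15C=C[C@@H](O1)[C@@](C)(Br)[C@@H](O)[C@H]5[C@@H]3C(=O)OC | intermediate
17 | ring-contracted aldehyde: ring A as 7-oxabicyclo[2.2.1]hept-2-ene (C3–O–C10 bridge α, C1=C2), C4 with CHO α and CH3 β, H5 β, 6β-CO2Me; rest as 13 | CC(C)[Si](C(C)C)(C(C)C)C#CC[C@]23CC4(OCCO4)CC[C@H]2[C@@]15C=C[C@@H](O1)[C@@](C)(C=O)[C@H]5[C@@H]3C(=O)OC | intermediate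
18 | triol: ring A cyclohex-2-ene with 10α-OH, C4 with CH2OH α and CH3 β; 6β-CH2OH; rest as 13 | CC(C)[Si](C(C)C)(C(C)C)C#CC[C@]23CC4(OCCO4)CC[C@H]2[C@]1(O)CC=C[C@@](C)(CO)[C@H]1[C@@H]3CO | intermediate
19 | 7-O-tert-butyldimethylsilyl ether of 18 | CC(C)[Si](C(C)C)(C(C)C)C#CC[C@]23CC4(OCCO4)CC[C@H]2[C@]1(O)CC=C[C@@](C)(CO)[C@H]1[C@@H]3CO[Si](C)(C)C(C)(C)C | intermediate
20 | 19,10-lactone of 19 (2,3-alkene, 7-silyl ether, C13 dioxolane, silyl alkyne) | CC(C)[Si](C(C)C)(C(C)C)C#CC[C@]23CC4(OCCO4)CC[C@H]2[C@@]12CC=C[C@@](C)(C(=O)O1)[C@H]2[C@@H]3CO[Si](C)(C)C(C)(C)C | intermediate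
21 | 7-alcohol with terminal alkyne (19,10-lactone, 2,3-alkene, C13 dioxolane) | C#CC[C@]23CC4(OCCO4)CC[C@H]2[C@@]12CC=C[C@@](C)(C(=O)O1)[C@H]2[C@@H]3CO | intermediate
22 | 7-carboxylic acid of 21 (C13 dioxolane) | C#CC[C@]23CC4(OCCO4)CC[C@H]2[C@@]12CC=C[C@@](C)(C(=O)O1)[C@H]2[C@@H]3C(=O)O | intermediate
23 | 13-ketone of 22 | C#CC[C@]23CC(=O)CC[C@H]2[C@@]12CC=C[C@@](C)(C(=O)O1)[C@H]2[C@@H]3C(=O)O | intermediate
24 | 2β,3β-diol of 23 | C#CC[C@]23CC(=O)CC[C@H]2[C@@]12C[C@H](O)[C@H](O)[C@@](C)(C(=O)O1)[C@H]2[C@@H]3C(=O)O | intermediate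
25 | the target gibberellin (2β,3β,10,13-tetrahydroxy-20-norgibberell-16-ene-7,19-dioic acid 19,10-lactone) | C=C1C[C@]23C[C@@]1(O)CC[C@H]2[C@@]12C[C@H](O)[C@H](O)[C@@](C)(C(=O)O1)[C@H]2[C@@H]3C(=O)O | target

**Count.** Total steps: 19. Longest linear sequence: 19 (from 1 or 2).

**Steps most likely to fail**

Step 9. The oxyallyl cation may be captured by trifluoroethanol or collapse by Favorskii rearrangement before it reaches the furan, and closure through the compact arrangement would give the cis ring fusion at C5. Fallback: setting out from 12, C5 is brominated through its trimethylsilyl enol ether (Me3SiOTf, Et3N; then NBS, −78 °C) to the α,α,α′-tribromoketone F1. F1 is then reduced with Zn–Cu couple in THF at −10 °C. This makes a zinc-bound bromo-oxyallyl by reduction instead of by base-induced ionisation, with no alcohol solvent or free enolate present, and its cycloaddition to the furan comes back to the route at 13.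

Step 12. Loss of HBr toward the C18 methyl, or displacement of bromide by the C19 oxygen, may outrun the 1,2-shift if the antiperiplanar alignment is poorer than expected. Fallback: setting out from 13, taken to its silyl enol ether 14 as in step 10, the enol ether is oxidised with PhI(OAc)2 and BF3·OEt2 in methanol. This is the oxidative ring contraction of a cyclic ketone by a hypervalent iodine reagent: iodination of C4 from the bridge face, methanol addition at C19, then shift of C5 with loss of iodobenzene. It should give the ring-contracted diester F2, with C19 as a methyl ester. After NaOMe equilibration of C6, the conditions of step 13 reduce both esters and open the bridge, coming back to the route at 18.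

Step 13. Hydroalumination may place aluminium on C1 and so cleave C10–O, or the nickel hydride may add to the silyl alkyne. Fallback: setting out from 17, LiAlH4 in THF reduces aldehyde and ester to the diol F3. Hydrostannation of the strained alkene (Bu3SnH, Pd(OH)2 on carbon, THF) then places tin on C2 from the bridge face, giving the stannane F4. MeLi (excess, THF, −78 → 0 °C) effects tin–lithium exchange, and the C2 carbanion expels the C3 oxygen, coming back to the route at 18.

Further compounds
F1 | step 9 | methyl 3,5,5-tribromo-4-oxo-2-[ring as in 10]hexanoate (both C5 epimers) | CC(C)[Si](C(C)C)(C(C)C)C#CC[C@]1([C@H](C(Br)C(=O)C(C)(Br)Br)C(=O)OC)CC2(OCCO2)CC[C@H]1c1ccco1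
F2 | step 12 | analogue of 17 with C19 as methyl ester (C4 with CO2Me α and CH3 β) | CC(C)[Si](C(C)C)(C(C)C)C#CC[C@]23CC4(OCCO4)CC[C@H]2[C@@]15C=C[C@@H](O1)[C@@](C)(C(=O)OC)[C@H]5[C@@H]3C(=O)OC
F3 | step 13 | diol of 17 (19-CH2OH and 7-CH2OH, oxygen bridge intact) | CC(C)[Si](C(C)C)(C(C)C)C#CC[C@]23CC4(OCCO4)CC[C@H]2[C@@]15C=C[C@@H](O1)[C@@](C)(CO)[C@H]5[C@@H]3CO
F4 | step 13 | 2-tributylstannyl derivative of F3 (tin on C2 syn to the oxygen bridge, C1 saturated) | CC(C)[Si](C(C)C)(C(C)C)C#CC[C@]23CC4(OCCO4)CC[C@H]2[C@@]15C[C@@H]([Sn](CCCC)(CCCC)CCCC)[C@@H](O1)[C@@](C)(CO)[C@H]5[C@@H]3CO
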